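At late times target stands at 100.3% in the autumn run and 100.1% in the winter run, level within the scatter, so a repeat has to watch the early curve: at 10.0 min the winter run holds less target, 48.1% against 58.1%.

| setting | autumn | winter | flask |
|---|---|---|---|
| substrate | 0.40 M | 0.40 M | 0.40 M |
| reagent | 5 equiv | 5 equiv | 5.00 equiv |
| free catalyst | 3.3 mol% | 3.3 mol% | 3.3 mol% |
| impurity | 2.2 mM | 4.9 mM | 3.3 mM |
| remark | run made earlier | run made earlier |  |

| run | time / min | target / % |
|---|---|---|
| autumn | 10.0 | 58.1 |
| autumn | 20.0 | 89.2 |
| autumn | 30.0 | 98.5 |
| autumn | 40.0 | 100.0 |
| autumn | 50.0 | 100.3 |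
| autumn | 60.0 | 100.0 |
| autumn | 80.0 | 100.3 |
| winter | 10.0 | 48.1 |
| winter | 20.0 | 77.6 |
| winter | 30.0 | 92.8 |
| winter | 40.0 | 98.0 |
| winter | 50.0 | 99.5 |
| winter | 60.0 | 100.3 |
| winter | 80.0 | 100.1 |

(each reading ± 0.5 percentage points)

- no earlier run changes the charge of free catalyst; that part of a forecast is a guess

- apparent order in free catalyst when 20% of the substrate are converted (percent change of the rate of making target for one percent more free catalyst charged)

Impurity charged, as a fraction of the free catalyst charged, differs between the flasks:

autumn 0.167, winter 0.371, flask 0.250

Call this the lost share. If the rate follows the catalyst left, one minus the lost share, then apparent order = 1/(1 − lost share). One percent on the impurity, the loading or the substrate concentration moves that order by 0.333 percent, so all of them matter. Reagent equivalents stay the same in both runs and do not enter this rule. No run changes the loading, so the rule itself is an assumption.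

My reckoning tests it on the runs. The rule predicts a winter-to-autumn rate ratio of:

0.755

First-order constants read at 10.0 min give:

autumn 0.0870 min⁻¹, winter 0.0656 min⁻¹, ratio 0.754

Putting that ratio back in gives the catalyst lost per impurity, as a reading:

(1 − ratio)/(winter share − ratio × autumn share) = 1.00

A second round with this value gives the flask's order:

1/(1 − 1.00 × 0.250) = 1.33

The forecast gives 1.33, with this warning: “No run varied the catalyst charge, so the true order and the binding stoichiometry are assumed”.

The flask gives 1.3, so the forecast stands.

    reagent + free catalyst → catalyst intermediate A (k = 4.26 M⁻¹ min⁻¹)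
    catalyst intermediate A → by-product + catalyst intermediate B (k = 10.4 min⁻¹)
    substrate + catalyst intermediate B → catalyst intermediate C (k = 17.7 M⁻¹ min⁻¹)
    catalyst intermediate C ⇌ free catalyst + target (K = 0.990 M, k = 92.7 min⁻¹)
    free catalyst + impurity → spent catalyst (k = 2240 M⁻¹ min⁻¹)

By 0.150 h the flask holds impurity at 0% of its charge and spent catalyst at 25.0% of the catalyst charged, which is the lost share 25.0%, and spent catalyst still stands at 25.0% after 15.0 h. In this flask the turning of free catalyst and impurity into spent catalyst, a catalyst poisoning, lifts the order at 20% conversion, reached at 0.0541 h, above one. Without that step the same flask runs at order 0.99 at that conversion, with a rate 1.33 times the actual one.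

(The earlier runs and the new flask stem from a simulated flask for substances that don't exist, and the scatter is random.)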